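**Retrosynthetic overview**

1. Last disconnection: the C3–O ester bond, giving the Z,Z-configured side-chain acid and the bicyclic hydroxy-diosphenol (eremophilane numbering: ring A = C1–C5 and C10, ring B = C5–C10, C11 = isopropylidene carbon).
2. Feature used: in ring B the ketone carbon C8 and the enol carbon C9 are together one enolised 1,2-dione. Each is bonded to an sp2 carbon (C7, which carries the isopropylidene, and the ring-fusion carbon C10), and these two are 1,4-related through the saturated C6–C5 link.
3. Key disconnection: C8–C9 is taken as an oxalyl dication (N,N′-dimethoxy-N,N′-dimethyloxamide) and C7/C10 as a 1,4-bis(alkenyllithium). One anionic [4+2] annulation makes C7–C8 and C9–C10 and gives the 1(10),7(11)-diene-8,9-dione, which is one conjugate hydride at C1 away from the diosphenol.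
4. Ring A is a cyclohexanone from the start: C3 by enantioselective deprotonation, C4 by trans cuprate addition, C5 by enolate alkylation with 1,2-dibromo-3-methylbut-2-ene; the C10 ketone becomes the alkenyl iodide.
5. Order of ring formation: ring A (present in the starting material), then ring B in the key step; the side-chain acid comes from syn-carbocupration of an ynoate and angeloylation.

Key step: step 11

Remark: bicyclic compounds are named with eremophilane numbers as defined above, and the sense of the chiral-amide deprotonation in step 4 is assumed to follow that known for 4-substituted cyclohexanones (the antipodal amine would be used otherwise).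

**Route**

Step 1
Reactants: 1 3-methylbut-2-enal
Product: 3 2-bromo-3-methylbut-2-enal, via dibromo aldehyde 2 (not isolated)
Conditions: Br2, CH2Cl2, −78 → 0 °C; then Et3N, 0 °C → rt
Reagents that add atoms: bromine, BrBr
Why: Bromine adds across the enal C=C and triethylamine then removes the acidic α-hydrogen with loss of the tertiary β-bromide (bromination–dehydrobromination, E1cB), which returns the conjugated tetrasubstituted 2-bromoenal with no stereo element.

Step 2
Reactants: 3 2-bromo-3-methylbut-2-enal
Product: 4 2-bromo-3-methylbut-2-en-1-ol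
Conditions: NaBH4, CeCl3·7H2O, MeOH, 0 °C
Reagents that add atoms: none
Why: Luche reduction delivers hydride 1,2 to the aldehyde and leaves the bromoalkene untouched.

Step 3
Reactants: 4 2-bromo-3-methylbut-2-en-1-ol
Product: 5 1,2-dibromo-3-methylbut-2-ene
Conditions: PBr3, Et2O, 0 °C
Reagents that add atoms: phosphorus tribromide, BrP(Br)Br
Why: Alcohol-to-bromide conversion with PBr3 (SN2 displacement of the bromophosphite ester); the unrearranged primary allylic bromide is also the more stable regioisomer.

Step 4
Reactants: 6 4-(tert-butyldimethylsilyloxy)cyclohexan-1-one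
Product: 7 (R)-tert-butyldimethyl{[4-(trimethylsilyloxy)cyclohex-3-en-1-yl]oxy}silane
Conditions: bis[(S)-1-phenylethyl]amine, n-BuLi, LiCl, THF, −78 °C; then TMSCl and 6, −100 → −78 °C
Reagents that add atoms: chlorotrimethylsilane, C[Si](C)(C)Cl
Why: Enantioselective deprotonation of a prochiral 4-substituted cyclohexanone by a C2-symmetric chiral lithium amide with internal silyl quench (desymmetrisation): the amide removes one of the two enantiotopic axial α-hydrogens, which fixes the later C3 centre as R.

Step 5
Reactants: 7 (R)-tert-butyldimethyl{[4-(trimethylsilyloxy)cyclohex-3-en-1-yl]oxy}silane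
Product: 8 (R)-4-(tert-butyldimethylsilyloxy)cyclohex-2-en-1-one
Conditions: Pd(OAc)2 (10 mol %), O2 (1 atm), DMSO, rt
Reagents that add atoms: none
Why: Saegusa–Ito oxidation in its aerobic catalytic form: β-hydride elimination of the palladium enolate occurs only on the enol ether side, so the double bond appears next to the stereocentre, which is not touched.

Step 6
Reactants: 8 (R)-4-(tert-butyldimethylsilyloxy)cyclohex-2-en-1-one
Product: 9 (R)-4-(tert-butyldimethylsilyloxy)-2-iodocyclohex-2-en-1-one
Conditions: I2, pyridine, CH2Cl2, 0 °C → rt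
Reagents that add atoms: iodine, II
Why: α-Iodination of a cyclic enone by pyridine conjugate addition, iodination of the enolate and elimination; the weakly basic medium should not enolise toward C4.

Step 7
Reactants: 9 (R)-4-(tert-butyldimethylsilyloxy)-2-iodocyclohex-2-en-1-one
Product: 10 (R)-4-(tert-butyldimethylsilyloxy)-2-methylcyclohex-2-en-1-one
Conditions: Me4Sn, Pd2(dba)3 (cat.), AsPh3, CuI (cat.), NMP, 80 °C
Reagents that add atoms: tetramethylstannane, C[Sn](C)(C)C
Why: Stille coupling of the α-iodoenone with tetramethyltin under neutral conditions, which avoids γ-deprotonation and loss of the silyloxy stereocentre.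

Step 8
Reactants: 10 (R)-4-(tert-butyldimethylsilyloxy)-2-methylcyclohex-2-en-1-one
Product: 11 tert-butyl{[(1R,2R)-2,3-dimethyl-4-(trimethylsilyloxy)cyclohex-3-en-1-yl]oxy}dimethylsilane
Conditions: Me2CuLi (from MeLi and CuI), TMSCl, THF, −78 °C; Et3N, aq. NaHCO3
Reagents that add atoms: lithium dimethylcuprate, [Li+].C[Cu-]C; chlorotrimethylsilane, C[Si](C)(C)Cl
Why: Cuprate conjugate addition accelerated by TMSCl: methyl is delivered to the face anti to the adjacent silyloxy group, which sets C4 trans to the C3 oxygen, and the enolate is trapped regiospecifically as the tetrasubstituted silyl enol ether.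

Step 9
Reactants: 11 tert-butyl{[(1R,2R)-2,3-dimethyl-4-(trimethylsilyloxy)cyclohex-3-en-1-yl]oxy}dimethylsilane; 5 1,2-dibromo-3-methylbut-2-ene
Product: 13 (2R,3R,4R)-2-(2-bromo-3-methylbut-2-en-1-yl)-4-(tert-butyldimethylsilyloxy)-2,3-dimethylcyclohexan-1-one, via lithium enolate 12 (not isolated)
Conditions: MeLi, THF, 0 °C; then 5, HMPA, −78 → 0 °C
Reagents that add atoms: methyllithium, [Li]C (lithium atom of 12 only)
Why: Regiospecific lithium enolate formation by Si–O cleavage and SN2 C-alkylation with the allylic bromide; A(1,2) strain with the C5 methyl holds the C4 methyl pseudoaxial and the electrophile should enter the opposite face, so the two methyls end cis and quaternary C5 is set (as with 2,3-dimethylcyclohexanone enolates).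

Step 10
Reactants: 13 (2R,3R,4R)-2-(2-bromo-3-methylbut-2-en-1-yl)-4-(tert-butyldimethylsilyloxy)-2,3-dimethylcyclohexan-1-one
Product: 15 tert-butyl{[(1R,2R,3R)-3-(2-bromo-3-methylbut-2-en-1-yl)-4-iodo-2,3-dimethylcyclohex-4-en-1-yl]oxy}dimethylsilane, via hydrazone 14 (not isolated)
Conditions: N2H4·H2O, Et3N, EtOH, 80 °C; then I2, 1,1,3,3-tetramethylguanidine, THF, 0 °C → rt
Reagents that add atoms: hydrazine, NN (nitrogen atoms of 14 only); iodine, II
Why: Hydrazone formation followed by the Barton vinyl iodide synthesis (oxidation to the diazo compound, iodination, loss of N2, elimination); C1 is the only α-carbon with hydrogen, so the alkenyl iodide is regiodefined, and the tetrasubstituted bromoalkene is inert to iodine and amidine base.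

Step 11
Reactants: 15 tert-butyl{[(1R,2R,3R)-3-(2-bromo-3-methylbut-2-en-1-yl)-4-iodo-2,3-dimethylcyclohex-4-en-1-yl]oxy}dimethylsilane; 16 N,N′-dimethoxy-N,N′-dimethyloxamide
Product: 19 (3R,4R,5R)-3-(tert-butyldimethylsilyloxy)eremophila-1(10),7(11)-diene-8,9-dione, via bis(alkenyllithium) 17 (not isolated), via dilithium bis(hemiaminal) 18 (not isolated)
Conditions: t-BuLi (4.2 equiv), Et2O, −78 °C; then 16 (1.0 equiv in THF, slow addition), −78 → 0 °C; aq. NH4Cl
Reagents that add atoms: tert-butyllithium, [Li]C(C)(C)C (lithium atoms of 17 and 18 only)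
Why: Proposed new method: double halogen–lithium exchange (alkenyl iodide at C10, alkenyl bromide at C7; irreversible with t-BuLi at −78 °C) should give bis(alkenyllithium) 17, one C–Li of which adds to one N-methoxy-N-methylamide carbonyl of 16 and the other, now intramolecularly, to the neighbouring one, so that C7–C8 and C9–C10 are both in place before either chelated tetrahedral hemiaminal of 18 collapses, and aqueous work-up then releases the 1,2-dione. The closest known reaction types are the preparation of 1,2-diketones from two equivalents of an organolithium and this oxamide, and ring-forming double additions of 1,4-dilithio reagents to bis-electrophiles (for example siloles from 1,4-dilithio-1,3-dienes and dichlorosilanes); new is the closure of a carbocyclic 1,2-dione by a bis(alkenyllithium) whose two carbanions are insulated by the saturated C6–C5 link. Ring B is closed by a 6-exo-trig addition of the second alkenyllithium to the adjacent amide carbonyl, overall an anionic [4+2] annulation in which the oxamide acts as an oxalyl dication. No stereocentre of the target is made (C8 and C9 of 18 become carbonyls), and C3, C4 and C5 carry no acidic hydrogen and are remote from the carbanions. The selectivities needed are ketone-level mono-addition at each carbonyl and cyclisation over oligomerisation: the lithium-chelated hemiaminals stop over-addition and stop the second C–Li from attacking C8 (which would give a cyclopentenol), and slow addition of one equivalent of 16 to dilute 17 keeps the second addition intramolecular.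

Step 12
Reactants: 19 (3R,4R,5R)-3-(tert-butyldimethylsilyloxy)eremophila-1(10),7(11)-diene-8,9-dione
Product: 20 (3R,4R,5R)-3-(tert-butyldimethylsilyloxy)-9-hydroxyeremophila-7(11),9-dien-8-one
Conditions: [(Ph3P)CuH]6 (0.4 equiv), H2O (5 equiv), benzene–THF, rt
Reagents that add atoms: none
Why: Conjugate reduction of an enone by a phosphine-stabilised copper hydride: hydride should add to C1, the monosubstituted β-carbon of the C1=C10–C9=O enone, rather than to the β,β-dimethyl C11, and O-protonation of the copper enolate gives the hydrogen-bonded C9 enol (the diosphenol) directly, with no new stereocentre.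

Step 13
Reactants: 20 (3R,4R,5R)-3-(tert-butyldimethylsilyloxy)-9-hydroxyeremophila-7(11),9-dien-8-one
Product: 21 (3R,4R,5R)-3,9-dihydroxyeremophila-7(11),9-dien-8-one
Conditions: HF·pyridine, pyridine, THF, 0 °C → rt
Reagents that add atoms: none
Why: Fluoride-induced cleavage of the secondary silyl ether under buffered conditions, which the enol, the enone and the isopropylidene should tolerate.

Step 14
Reactants: 22 tert-butyldimethyl(prop-2-yn-1-yloxy)silane
Product: 24 tert-butyl 4-(tert-butyldimethylsilyloxy)but-2-ynoate, via lithium acetylide 23 (not isolated)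
Conditions: n-BuLi, THF, −78 °C; then Boc2O, −78 → 0 °C
Reagents that add atoms: n-butyllithium, [Li]CCCC (lithium atom of 23 only); di-tert-butyl dicarbonate, CC(C)(C)OC(=O)OC(=O)OC(C)(C)C
Why: C-Acylation of a lithium acetylide with di-tert-butyl dicarbonate gives the tert-butyl alkynoate directly.

Step 15
Reactants: 24 tert-butyl 4-(tert-butyldimethylsilyloxy)but-2-ynoate
Product: 25 tert-butyl (Z)-4-(tert-butyldimethylsilyloxy)-3-methylbut-2-enoate
Conditions: Me2CuLi (from MeLi and CuI), THF, −78 °C; MeOH quench at −78 °C
Reagents that add atoms: lithium dimethylcuprate, [Li+].C[Cu-]C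
Why: syn-Carbocupration of the ynoate at −78 °C (methyl and copper add to the same face) and protonation with retention place CH2OSi and the ester cis, which sets the Z trisubstituted alkene.

Step 16
Reactants: 25 tert-butyl (Z)-4-(tert-butyldimethylsilyloxy)-3-methylbut-2-enoate
Product: 26 tert-butyl (Z)-4-hydroxy-3-methylbut-2-enoate
Conditions: HF·pyridine, pyridine, THF, 0 °C
Reagents that add atoms: none
Why: Desilylation with buffered HF; the absence of alkoxide and the poor leaving-group ability of tert-butoxide should keep the cis hydroxy ester from closing to the butenolide.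

Step 17
Reactants: 27 angelic acid, (Z)-2-methylbut-2-enoic acid; 26 tert-butyl (Z)-4-hydroxy-3-methylbut-2-enoate
Product: 29 tert-butyl (Z)-3-methyl-4-{[(Z)-2-methylbut-2-enoyl]oxy}but-2-enoate, via mixed anhydride 28 (not isolated)
Conditions: 2,4,6-trichlorobenzoyl chloride, Et3N, toluene, rt; then 26, rt → 40 °C
Reagents that add atoms: 2,4,6-trichlorobenzoyl chloride, O=C(Cl)c1c(Cl)cc(Cl)cc1Cl (aroyl group of 28 only)
Why: Yamaguchi esterification through the mixed anhydride without a nucleophilic amine catalyst: the primary alcohol attacks the less hindered angeloyl carbonyl, and leaving out DMAP avoids addition–elimination isomerisation of the Z-angelate to the tiglate.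

Step 18
Reactants: 29 tert-butyl (Z)-3-methyl-4-{[(Z)-2-methylbut-2-enoyl]oxy}but-2-enoate
Product: 30 (Z)-3-methyl-4-{[(Z)-2-methylbut-2-enoyl]oxy}but-2-enoic acid
Conditions: CF3CO2H, CH2Cl2, 0 °C
Reagents that add atoms: none
Why: Acidolysis of the tert-butyl ester (E1 loss of isobutene) should leave the primary allylic angelate and both Z alkenes untouched at low temperature.

Step 19
Reactants: 21 (3R,4R,5R)-3,9-dihydroxyeremophila-7(11),9-dien-8-one; 30 (Z)-3-methyl-4-{[(Z)-2-methylbut-2-enoyl]oxy}but-2-enoic acid
Product: 31 (3R,4R,5R)-9-hydroxy-8-oxoeremophila-7(11),9-dien-3-yl (Z)-3-methyl-4-{[(Z)-2-methylbut-2-enoyl]oxy}but-2-enoate (CNP0228871.1)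
Conditions: N,N′-diisopropylcarbodiimide, DMAP (0.1 equiv), CH2Cl2, 0 °C → rt
Reagents that add atoms: none
Why: Steglich esterification: the equatorial secondary C3 hydroxyl should be acylated in preference to the C9 enol hydroxyl, which is hydrogen bonded to the C8 carbonyl and flanked by the fully substituted C10, and any enol ester formed is an active ester that returns the acyl group to DMAP; C3 reacts with retention.

**Compound list**

1 | 3-methylbut-2-enal | CC(C)=CC=O | starting material
2 | 2,3-dibromo-3-methylbutanal | O=CC(Br)C(C)(C)Br | intermediate (not isolated)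
3 | 2-bromo-3-methylbut-2-enal | O=CC(Br)=C(C)C | intermediate
4 | 2-bromo-3-methylbut-2-en-1-ol | OCC(Br)=C(C)C | intermediate
5 | 1,2-dibromo-3-methylbut-2-ene | BrCC(Br)=C(C)C | intermediate
6 | 4-(tert-butyldimethylsilyloxy)cyclohexan-1-one | CC(C)(C)[Si](C)(C)OC1CCC(=O)CC1 | starting material
7 | (R)-tert-butyldimethyl{[4-(trimethylsilyloxy)cyclohex-3-en-1-yl]oxy}silane | CC(C)(C)[Si](C)(C)O[C@@H]1CCC(O[Si](C)(C)C)=CC1 | intermediate
8 | (R)-4-(tert-butyldimethylsilyloxy)cyclohex-2-en-1-one | CC(C)(C)[Si](C)(C)O[C@@H]1CCC(=O)C=C1 | intermediate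
9 | (R)-4-(tert-butyldimethylsilyloxy)-2-iodocyclohex-2-en-1-one | CC(C)(C)[Si](C)(C)O[C@@H]1CCC(=O)C(I)=C1 | intermediate
10 | (R)-4-(tert-butyldimethylsilyloxy)-2-methylcyclohex-2-en-1-one | CC(C)(C)[Si](C)(C)O[C@@H]1CCC(=O)C(C)=C1 | intermediate
11 | tert-butyl{[(1R,2R)-2,3-dimethyl-4-(trimethylsilyloxy)cyclohex-3-en-1-yl]oxy}dimethylsilane | CC(C)(C)[Si](C)(C)O[C@@H]1CCC(O[Si](C)(C)C)=C(C)[C@H]1C | intermediate
12 | lithium (3R,4R)-4-(tert-butyldimethylsilyloxy)-2,3-dimethylcyclohex-1-en-1-olate | CC(C)(C)[Si](C)(C)O[C@@H]1CCC(O[Li])=C(C)[C@H]1C | intermediate (not isolated)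
13 | (2R,3R,4R)-2-(2-bromo-3-methylbut-2-en-1-yl)-4-(tert-butyldimethylsilyloxy)-2,3-dimethylcyclohexan-1-one | CC(C)(C)[Si](C)(C)O[C@@H]1CCC(=O)[C@](C)(CC(Br)=C(C)C)[C@H]1C | intermediate
14 | hydrazone of 13 | CC(C)(C)[Si](C)(C)O[C@@H]1CCC(=NN)[C@](C)(CC(Br)=C(C)C)[C@H]1C | intermediate (not isolated)
15 | tert-butyl{[(1R,2R,3R)-3-(2-bromo-3-methylbut-2-en-1-yl)-4-iodo-2,3-dimethylcyclohex-4-en-1-yl]oxy}dimethylsilane | CC(C)(C)[Si](C)(C)O[C@@H]1CC=C(I)[C@](C)(CC(Br)=C(C)C)[C@H]1C | intermediate
16 | N,N′-dimethoxy-N,N′-dimethyloxamide | CON(C)C(=O)C(=O)N(C)OC | starting material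
17 | bis(alkenyllithium) from 15 (lithium at C10 and C7) | CC(C)(C)[Si](C)(C)O[C@@H]1CC=C([Li])[C@](C)(CC([Li])=C(C)C)[C@H]1C | intermediate (not isolated)
18 | dilithium 8,9-bis[methoxy(methyl)amino]-8,9-diolate adduct (ring B closed) | CC(C)(C)[Si](C)(C)O[C@@H]1CC=C2C(O[Li])(N(C)OC)C(O[Li])(N(C)OC)C(=C(C)C)C[C@]2(C)[C@H]1C | intermediate (not isolated)
19 | (3R,4R,5R)-3-(tert-butyldimethylsilyloxy)eremophila-1(10),7(11)-diene-8,9-dione | CC(C)(C)[Si](C)(C)O[C@@H]1CC=C2C(=O)C(=O)C(=C(C)C)C[C@]2(C)[C@H]1C | intermediate
20 | (3R,4R,5R)-3-(tert-butyldimethylsilyloxy)-9-hydroxyeremophila-7(11),9-dien-8-one | CC(C)(C)[Si](C)(C)O[C@@H]1CCC2=C(O)C(=O)C(=C(C)C)C[C@]2(C)[C@H]1C | intermediate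
21 | (3R,4R,5R)-3,9-dihydroxyeremophila-7(11),9-dien-8-one | O[C@@H]1CCC2=C(O)C(=O)C(=C(C)C)C[C@]2(C)[C@H]1C | intermediate
22 | tert-butyldimethyl(prop-2-yn-1-yloxy)silane | C#CCO[Si](C)(C)C(C)(C)C | starting material
23 | lithium acetylide of 22 | [Li]C#CCO[Si](C)(C)C(C)(C)C | intermediate (not isolated)
24 | tert-butyl 4-(tert-butyldimethylsilyloxy)but-2-ynoate | CC(C)(C)OC(=O)C#CCO[Si](C)(C)C(C)(C)C | intermediate
25 | tert-butyl (Z)-4-(tert-butyldimethylsilyloxy)-3-methylbut-2-enoate | CC(C)(C)[Si](C)(C)OC/C(C)=C\C(=O)OC(C)(C)C | intermediate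
26 | tert-butyl (Z)-4-hydroxy-3-methylbut-2-enoate | OC/C(C)=C\C(=O)OC(C)(C)C | intermediate
27 | angelic acid, (Z)-2-methylbut-2-enoic acid | C/C=C(/C)C(=O)O | starting material
28 | (Z)-2-methylbut-2-enoic 2,4,6-trichlorobenzoic anhydride | C/C=C(/C)C(=O)OC(=O)c1c(Cl)cc(Cl)cc1Cl | intermediate (not isolated)
29 | tert-butyl (Z)-3-methyl-4-{[(Z)-2-methylbut-2-enoyl]oxy}but-2-enoate | C/C=C(/C)C(=O)OC/C(C)=C\C(=O)OC(C)(C)C | intermediate
30 | (Z)-3-methyl-4-{[(Z)-2-methylbut-2-enoyl]oxy}but-2-enoic acid | C/C=C(/C)C(=O)OC/C(C)=C\C(=O)O | intermediate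
31 | (3R,4R,5R)-9-hydroxy-8-oxoeremophila-7(11),9-dien-3-yl (Z)-3-methyl-4-{[(Z)-2-methylbut-2-enoyl]oxy}but-2-enoate | C/C=C(/C)C(=O)OC/C(C)=C\C(=O)O[C@@H]1CCC2=C(O)C(=O)C(=C(C)C)C[C@]2(C)[C@H]1C | target

**Step count and risks**

Total step count: 19. Longest linear sequence: 11 steps (steps 4–13 and 19, from 6).

Steps most likely to fail:

1. Step 11 (proposed new method). Ring closure may be outrun by intermolecular addition to a second oxamide (oligomers), or the first hemiaminal may collapse early so that the second alkenyllithium attacks C8. The fallback makes the two C–C bonds independently of ring closure, with known reactions. Setting out from 15, the same double halogen–lithium exchange is quenched with excess DMF (formylation of alkenyllithiums) to give the bis-aldehyde F1. SmI2 in THF/t-BuOH then closes ring B by intramolecular pinacol coupling of the two aldehydes to the 8,9-diol F2, and Swern oxidation of the diol gives dione 19, where the route is rejoined.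

2. Step 19. The C9 enol hydroxyl may compete for the activated acid, and the activated Z-acid may isomerise or deconjugate under amine base. The fallback masks the enol and uses a base-free activation. Setting out from 20, acetic anhydride/pyridine gives the enol acetate F3 and HF·pyridine frees the C3 hydroxyl to give the hydroxy enol acetate F4. The acid chloride of 30 (from 1-chloro-N,N,2-trimethylprop-1-enylamine, then 2,6-lutidine) acylates C3 to give the ester enol acetate F5, and ammonia in methanol at −20 °C removes the activated enol acetate selectively to return to 31.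

3. Step 9. The allylic bromide may enter on the wrong face, because in the reactive half-chair the axial C3 silyloxy group shields the face anti to the C4 methyl; O-alkylation is a second loss. The fallback introduces the two C5 substituents in the opposite order, so that the same facial bias gives the other, needed epimer. Setting out from 8, lithium dimethylcuprate/TMSCl gives the silyl enol ether F6, and MeLi followed by 5 gives the monoalkylated ketone F7. Thermodynamic enolisation toward the more substituted α-carbon (t-BuOK, t-BuOH–THF) with methyl iodide then returns to 13.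

**Further compounds**

F1 | step 11 | (4R,5R,6R)-4-(tert-butyldimethylsilyloxy)-6-(2-formyl-3-methylbut-2-en-1-yl)-5,6-dimethylcyclohex-1-ene-1-carbaldehyde | CC(C)(C)[Si](C)(C)O[C@@H]1CC=C(C=O)[C@](C)(CC(C=O)=C(C)C)[C@H]1C
F2 | step 11 | (3R,4R,5R)-3-(tert-butyldimethylsilyloxy)eremophila-1(10),7(11)-diene-8,9-diol (diol configuration not defined) | CC(C)(C)[Si](C)(C)O[C@@H]1CC=C2C(O)C(O)C(=C(C)C)C[C@]2(C)[C@H]1C
F3 | step 19 | (3R,4R,5R)-3-(tert-butyldimethylsilyloxy)-8-oxoeremophila-7(11),9-dien-9-yl acetate | CC(C)(C)[Si](C)(C)O[C@@H]1CCC2=C(OC(C)=O)C(=O)C(=C(C)C)C[C@]2(C)[C@H]1C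
F4 | step 19 | (3R,4R,5R)-3-hydroxy-8-oxoeremophila-7(11),9-dien-9-yl acetate | O[C@@H]1CCC2=C(OC(C)=O)C(=O)C(=C(C)C)C[C@]2(C)[C@H]1C
F5 | step 19 | 9-O-acetyl derivative of 31 | C/C=C(/C)C(=O)OC/C(C)=C\C(=O)O[C@@H]1CCC2=C(OC(C)=O)C(=O)C(=C(C)C)C[C@]2(C)[C@H]1C
F6 | step 9 | tert-butyldimethyl{[(1R,2R)-2-methyl-4-(trimethylsilyloxy)cyclohex-3-en-1-yl]oxy}silane | CC(C)(C)[Si](C)(C)O[C@@H]1CCC(O[Si](C)(C)C)=C[C@H]1C
F7 | step 9 | (3R,4R)-2-(2-bromo-3-methylbut-2-en-1-yl)-4-(tert-butyldimethylsilyloxy)-3-methylcyclohexan-1-one | CC(C)(C)[Si](C)(C)O[C@@H]1CCC(=O)C(CC(Br)=C(C)C)[C@H]1C
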